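The constants are invented, and the outcome is calculated.

The number to start from is 2.5: at the start, by the forward rates, free catalyst takes up left-handed substrate that many times as fast as right-handed substrate.

left-handed substrate 20 mM; partner 22.0 mM; free catalyst 100 µM; right-handed substrate 20 mM

* the form that holds most of the catalyst when 30% of the left-handed substrate and right-handed substrate together are converted (catalyst intermediate A / catalyst intermediate B / free catalyst / spent catalyst)
* its share of the catalyst then
* apparent order in partner when 30% of the left-handed substrate and right-handed substrate together are converted (percent change of the rate of making left-handed product for one percent more partner charged)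

    free catalyst + left-handed substrate ⇌ catalyst intermediate A (K1 = 1100 M⁻¹, k1 = 1500 M⁻¹ s⁻¹)
    free catalyst + right-handed substrate ⇌ catalyst intermediate B (K2 = 1500 M⁻¹, k2 = 600 M⁻¹ s⁻¹)
    partner + catalyst intermediate A → free catalyst + left-handed product (k3 = 330 M⁻¹ s⁻¹)
    partner + catalyst intermediate B → free catalyst + right-handed product (k4 = 160 M⁻¹ s⁻¹)
    partner + free catalyst → spent catalyst (k5 = 0.31 M⁻¹ s⁻¹)
    partner ⇌ dormant form (K6 = 1.2, k6 = 0.014 s⁻¹)

Treat each intermediate as a tank. Its inflow is the uptake rate constant times c(substrate) times c(free catalyst), and its outflow constant is the fall-back constant (uptake constant over equilibrium constant) plus the onward constant times c(partner). Set inflow equal to outflow for both tanks and divide, and free catalyst and time drop out. The hold ratio is c(catalyst intermediate B) over c(catalyst intermediate A), and it is the uptake factor (the uptake rate of B over that of A, per free catalyst) times the outflow constant of A over that of B. Turn the question round: intermediate A leads when this ratio lies under 1. With the charges it stands at 0.880, so I expect intermediate A to lead at first.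

By my reckoning, 30% conversion means 12.0 mM of turnover, each taking one partner. Partner relaxes with dormant form at a half-life of 0.450 min, shorter than the 0.864 min of the run to that point, so I take them as roughly equilibrated, and c(partner) comes to about 4.55 mM. Dividing the two uptake rates removes time again. I try c(right-handed substrate) = 16.0 mM, which leaves c(left-handed substrate) = 12.0 mM, and their logarithmic falls stand in the ratio 2.29, against 2.50 for the uptake constants.

The uptake factor is now 0.533, so intermediate A would need an outflow ratio under 1.88, but this flask has 2.54. The hold ratio is therefore 1.35. Per free catalyst there are 6.29 of intermediate A and 8.52 of intermediate B. I leave spent catalyst out of this count, since its rate per free catalyst with partner as charged, 0.41 min⁻¹, is far less than the uptake's 1800 min⁻¹ with left-handed substrate as charged. The resting state is thus catalyst intermediate B, with 53.9%. The order I leave unreckoned.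

The forecast names catalyst intermediate B at 52% and gives an order of 2.4, arguing that “an extra 1% of charge raises the partner left at fixed conversion by well over 2%”.

The simulation of this flask gives catalyst intermediate B at 52.5% and an order of 3.6.

At 0.279 min, catalyst intermediate B falls back at 0.20 of the rate at which it goes on. With the readings at 10.0 min, where partner stands at 0.472% of its charge, the hold ratio comes to 2.27, and the flask then holds 65.0% in catalyst intermediate B against 28.6% in catalyst intermediate A.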